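**Retrosynthetic overview** (chain numbering C1 = CHBr terminus to C8 = CH2Cl; the oxolane oxygen joins C3 and C6)
1. The only ring is closed last: C6–O and C7–Br by 5-exo bromoetherification of bromohydrin 9 onto the (6E)-allylic chloride.
2. C3–O and C4–Br come from an enantioselective anti bromohydroxylation of the (3E)-alkene of achiral triene 8 (new method).
3. The C8–Cl bond comes from allylic alcohol 7 by Corey–Kim chlorination.
4. The C5–C6 bond comes from palladium-catalysed coupling of pentadienyl bromide 4 with the alkenylalane made from propargyl alcohol.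
5. Bromide 4 comes from commercial (E)-3-methylpent-2-en-4-yn-1-ol by hydrozirconation–bromination and PBr3.

Assumption: (DHQD)2PHAL is taken to give the (3S,4R) bromohydrin in step 5; if the facial sense is the opposite, the pseudoenantiomer (DHQ)2PHAL is used and nothing else changes.

**Step 1**
Reactants: 1 (2E)-3-methylpent-2-en-4-yn-1-ol
Product: 3 (2E,4E)-5-bromo-3-methylpenta-2,4-dien-1-ol, via dizirconated dienolate 2 (not isolated)
Conditions: Cp2Zr(H)Cl (2.2 equiv), THF, 0 °C to rt; then NBS (1.1 equiv), 0 °C
Reagents that add atoms: N-bromosuccinimide, O=C1CCC(=O)N1Br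
Why: Hydrozirconation adds Zr–H syn across the terminal alkyne with zirconium on the terminal carbon (the first equivalent is consumed by the hydroxyl group), and bromodezirconation goes with retention, so the new C1=C2 bond is E.

**Step 2**
Reactants: 3 (2E,4E)-5-bromo-3-methylpenta-2,4-dien-1-ol
Product: 4 (1E,3E)-1,5-dibromo-3-methylpenta-1,3-diene
Conditions: PBr3 (0.4 equiv), Et2O, −10 °C; used crude
Reagents that add atoms: phosphorus tribromide, BrP(Br)Br
Why: Conversion of a primary allylic alcohol to the bromide with PBr3 (SN2 at the activated phosphite ester); the conjugated primary bromide is the favoured allylic isomer, so both E double bonds are kept.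

**Step 3**
Reactants: 5 prop-2-yn-1-ol; 4 (1E,3E)-1,5-dibromo-3-methylpenta-1,3-diene (limiting)
Product: 7 (2E,5E,7E)-8-bromo-2,6-dimethylocta-2,5,7-trien-1-ol, via alkenylalane 6 (not isolated)
Conditions: AlMe3 (3 equiv), Cp2ZrCl2 (25 mol %), CH2Cl2, 0 °C to rt; then 4, Pd(PPh3)4 (3 mol %), THF, −20 to 0 °C
Reagents that add atoms: trimethylaluminium, C[Al](C)C
Why: Negishi zirconium-catalysed carboalumination adds Me and Al syn (Me to the internal carbon), which fixes the (E)-2-methylalkenyl geometry, and palladium-catalysed allyl–alkenyl cross-coupling joins the alane to the less substituted allyl terminus of 4, the allylic C–Br bond reacting with zerovalent palladium far faster than the vinyl C–Br bond.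

**Step 4**
Reactants: 7 (2E,5E,7E)-8-bromo-2,6-dimethylocta-2,5,7-trien-1-ol
Product: 8 (1E,3E,6E)-1-bromo-8-chloro-3,7-dimethylocta-1,3,6-triene
Conditions: NCS (1.2 equiv), Me2S (1.3 equiv), CH2Cl2, −20 to 0 °C
Reagents that add atoms: N-chlorosuccinimide, O=C1CCC(=O)N1Cl
Why: Corey–Kim chlorination: the allylic alkoxysulfonium salt is displaced by chloride at the primary carbon without allylic shift, and the diene and vinyl bromide are untouched.

**Step 5**
Reactants: 8 (1E,3E,6E)-1-bromo-8-chloro-3,7-dimethylocta-1,3,6-triene
Product: 9 (1E,3S,4R,6E)-1,4-dibromo-8-chloro-3,7-dimethylocta-1,6-dien-3-ol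
Conditions: (DHQD)2PHAL (10 mol %), PhCONHBr (1.05 equiv), (+)-10-camphorsulfonic acid (10 mol %), H2O (10 equiv), acetone, −30 °C
Reagents that add atoms: N-bromobenzamide, O=C(NBr)c1ccccc1; water, O
Why: Proposed new method: catalytic enantioselective anti 1,2-bromohydroxylation of a 1-bromo-1,3-diene; the protonated bis-cinchona ether carries Br+ from the N-bromoamide to the C3=C4 π-bond inside its phthalazine cleft, where the 2-bromovinyl group plays the part that the aryl ring plays in the known substrates; Br+ bonds to C4 because the charge is then spread over a tertiary 1-bromoallyl cation (C3 to C1), and catalyst-bound water attacks the tertiary C3 anti to the still-bridging bromine, so the 3E geometry is translated into (3S,4R) and the C3–O bond of the future ring is made; the C6=C7 alkene is deactivated by the allylic chlorine and has no conjugating group for recognition; the closest known reaction type is the (DHQD)2PHAL-catalysed asymmetric bromohydroxylation of styrenyl and cinnamyl alkenes with an N-bromoamide and water.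

**Step 6**
Reactants: 9 (1E,3S,4R,6E)-1,4-dibromo-8-chloro-3,7-dimethylocta-1,6-dien-3-ol
Product: 10 (2S,3R,5R)-3-bromo-2-[(E)-2-bromoethenyl]-5-[(2R)-2-bromo-1-chloropropan-2-yl]-2-methyloxolane
Conditions: TBCO (1.1 equiv), CH2Cl2, −20 to 0 °C, dark
Reagents that add atoms: 2,4,4,6-tetrabromocyclohexa-2,5-dien-1-one, O=C1C(Br)=CC(Br)(Br)C=C1Br
Why: 5-exo-trig bromoetherification: Br+ adds to C6=C7, the only alkene not deactivated by a vinylic bromine, and the tertiary hydroxyl attacks C6 anti to bromine (5-exo is preferred over 6-endo because CH2Cl destabilises charge at C7), so the 6E geometry gives the (6R,7R) pair; ring closure through an envelope with both C4–Br and the C6 side chain pseudo-equatorial places them cis (the 2,4-cis preference of 2-substituted pent-4-en-1-ols).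

**Compound list**
1 | (2E)-3-methylpent-2-en-4-yn-1-ol | C#C/C(C)=C/CO | starting material
2 | chlorobis(cyclopentadienyl)zirconium (2E,4E)-5-[chlorobis(cyclopentadienyl)zirconio]-3-methylpenta-2,4-dien-1-olate (dizirconated dienolate) | Cl[Zr](OC/C=C(C)/C=C/[Zr](Cl)(C1C=CC=C1)C1C=CC=C1)(C1C=CC=C1)C1C=CC=C1 | intermediate
3 | (2E,4E)-5-bromo-3-methylpenta-2,4-dien-1-ol | Br/C=C/C(C)=C/CO | intermediate
4 | (1E,3E)-1,5-dibromo-3-methylpenta-1,3-diene | Br/C=C/C(C)=C/CBr | intermediate
5 | prop-2-yn-1-ol | C#CCO | starting material
6 | [(1E)-3-(dimethylalumanyloxy)-2-methylprop-1-en-1-yl]dimethylalumane (alkenylalane) | C[Al](C)OC/C(C)=C/[Al](C)C | intermediate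
7 | (2E,5E,7E)-8-bromo-2,6-dimethylocta-2,5,7-trien-1-ol | OC/C(C)=C/C/C=C(C)/C=C/Br | intermediate
8 | (1E,3E,6E)-1-bromo-8-chloro-3,7-dimethylocta-1,3,6-triene | ClC/C(C)=C/C/C=C(C)/C=C/Br | intermediate
9 | (1E,3S,4R,6E)-1,4-dibromo-8-chloro-3,7-dimethylocta-1,6-dien-3-ol | Br/C=C/[C@](C)(O)[C@H](Br)C/C=C(C)/CCl | intermediate
10 | (2S,3R,5R)-3-bromo-2-[(E)-2-bromoethenyl]-5-[(2R)-2-bromo-1-chloropropan-2-yl]-2-methyloxolane | C[C@](Br)(CCl)[C@H]1C[C@@H](Br)[C@](C)(/C=C/Br)O1 | target

**Totals**
Total steps: 6. Longest linear sequence: 6 (1 → 3 → 4 → 7 → 8 → 9 → 10; propargyl alcohol 5 enters at step 3).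

**Steps most likely to fail**

Step 5 (the new bromohydroxylation). The risks are a low ee or the wrong facial sense without the aryl group of the known substrates, water adding at C1 (which leads to an enal after loss of HBr), and partial loss of anti selectivity through an open allyl cation. The fallback uses only known reactions and sets out from 7, coming back at 10. Sharpless asymmetric epoxidation of 7 with Ti(OiPr)4, D-(−)-diethyl tartrate and t-BuOOH gives [(2R,3R)-3-[(2E,4E)-5-bromo-3-methylpenta-2,4-dien-1-yl]-2-methyloxiran-2-yl]methanol F1. Appel chlorination (PPh3, CCl4) turns it into (2S,3R)-3-[(2E,4E)-5-bromo-3-methylpenta-2,4-dien-1-yl]-2-(chloromethyl)-2-methyloxirane F2. Anhydrous HBr in Et2O at −78 °C opens the protonated epoxide at the tertiary carbon with inversion to give (2R,3R,5E,7E)-2,8-dibromo-1-chloro-2,6-dimethylocta-5,7-dien-3-ol F3. NBS in MeCN then closes the ring by 5-endo-trig bromoetherification onto the diene, with the carbinol substituent pseudo-equatorial, to give 10. The weak point of this fallback is the regiochemistry of the HBr opening, since the chloromethyl group lowers the usual preference for the tertiary carbon.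

Step 6 (diastereoselectivity of the 5-exo closure). The C4–Br stereocentre steers the new C6/C7 pair only through a 1,3-relationship, so a ratio near 3:1 with a separable epimer pair is the realistic expectation. The fallback sets out from 9 and comes back at 10 without a new isolated compound. It replaces substrate control by reagent control: the cyclisation is run with a chiral Brønsted acid and Lewis base pair (a BINOL-derived phosphoric acid such as TRIP with Ph3P=S and N-bromophthalimide), and the acid enantiomer matched to 9 is chosen.

Step 3 (allyl–alkenyl coupling). The risks are insertion of zerovalent palladium into a vinyl C–Br bond of 4 or 7, and E/Z scrambling or branched coupling through the pentadienyl–palladium intermediate. The fallback sets out from 1 and comes back at 7, and installs the vinyl bromide only after the coupling. PBr3 converts 1 into (3E)-5-bromo-3-methylpent-3-en-1-yne F4. This bromide is coupled with alane 6 under the same palladium catalysis in THF, where zirconium-catalysed carboalumination of the free alkyne is suppressed, to give (2E,5E)-2,6-dimethylocta-2,5-dien-7-yn-1-ol F5. Hydrozirconation with Cp2Zr(H)Cl (2.2 equiv) followed by NBS then gives 7.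

**Further compounds**
F1 | step 5 | [(2R,3R)-3-[(2E,4E)-5-bromo-3-methylpenta-2,4-dien-1-yl]-2-methyloxiran-2-yl]methanol | OC[C@@]1(C)O[C@@H]1C/C=C(C)/C=C/Br
F2 | step 5 | (2S,3R)-3-[(2E,4E)-5-bromo-3-methylpenta-2,4-dien-1-yl]-2-(chloromethyl)-2-methyloxirane | ClC[C@@]1(C)O[C@@H]1C/C=C(C)/C=C/Br
F3 | step 5 | (2R,3R,5E,7E)-2,8-dibromo-1-chloro-2,6-dimethylocta-5,7-dien-3-ol | ClC[C@](C)(Br)[C@H](O)C/C=C(C)/C=C/Br
F0 | step 6 | none | none
F4 | step 3 | (3E)-5-bromo-3-methylpent-3-en-1-yne | C#C/C(C)=C/CBr
F5 | step 3 | (2E,5E)-2,6-dimethylocta-2,5-dien-7-yn-1-ol | OC/C(C)=C/C/C=C(C)/C#C
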